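The six-membered carbocycle (C4a, C5, C6, C7, C8, C8a) is disconnected at C4a–C8a. C8, C1′–C4′ and C8a are carried as a seven-membered lactone, on whose α-carbon C8 is made quaternary. C4a, C5, C6, C7 and the benzoyl group are carried as a 5-methyl-3-phenylisoxazol-4-yl ketone on that α-carbon. The key step exploits the vinylogous acidity of the isoxazole methyl group (C4a) and its 1,6-relationship to the lactone carbonyl (C8a): one deprotonation closes the carbocycle, opens the lactone and frees C4′–OH for chain extension, leaving C8 and C2′ untouched. The isoxazole masks the triketone and leaves only the C8a oxygen for the pyran.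

Key step: step 4

Atom labels: chromene numbering of the target (O1, C2, C3, C4, C4a, C5, C6, C7, C8, C8a); the chain on C8 is C1′H2–C2′H(isopropenyl)–C3′H2–C4′H=C5′(CH3)–CO2H.

Assumption: 7 is written as its C8a enol (the C8a ketone is a tautomer of the same compound), and the monooxygenase is taken to insert oxygen in the sense usual for 4-substituted cyclohexanones, which leads to the (S)-lactone.

Step 1
Reactants: 1 4-(prop-1-en-2-yl)cyclohexan-1-one
Product: 2 (5S)-5-(prop-1-en-2-yl)oxepan-2-one
Conditions: cyclohexanone monooxygenase (Acinetobacter type), NADP+ (cat.), glucose dehydrogenase, D-glucose (1.5 equiv), air, Tris buffer pH 8.5, 25 °C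
Reagents that add atoms: dioxygen, O=O
Why: Enzymatic Baeyer–Villiger oxidation, in which the enzyme-bound flavin hydroperoxide adds to the prochiral ketone and one of the two enantiotopic ring bonds migrates; this should turn C4 of the ketone into the (S)-configured C5 of the lactone (the future C2′) and, unlike a peracid, should leave the isopropenyl alkene untouched.

Step 2
Reactants: 2 (5S)-5-(prop-1-en-2-yl)oxepan-2-one; 3 5-methyl-3-phenyl-1,2-oxazole-4-carbonyl chloride
Product: 4 (5S)-3-[(5-methyl-3-phenyl-1,2-oxazol-4-yl)carbonyl]-5-(prop-1-en-2-yl)oxepan-2-one (C3 epimers and enol form)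
Conditions: LiHMDS [LiN(SiMe3)2] (2.1 equiv), THF, −78 °C; then 3 (1.05 equiv), −78 to −40 °C; AcOH quench
Reagents that add atoms: 5-methyl-3-phenyl-1,2-oxazole-4-carbonyl chloride (compound 3), Cc1onc(-c2ccccc2)c1C(=O)Cl
Why: Crossed Claisen-type C-acylation of the lactone lithium enolate by the acid chloride, in which the second equivalent of base turns the more acidic β-keto lactone into its enolate as it forms and so prevents double acylation; the new C3 centre needs no control because it becomes planar again in step 3.

Step 3
Reactants: 4 (5S)-3-[(5-methyl-3-phenyl-1,2-oxazol-4-yl)carbonyl]-5-(prop-1-en-2-yl)oxepan-2-one; 5 1-bromo-3-methylbut-2-ene (prenyl bromide)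
Product: 6 (3S,5S)-3-[(5-methyl-3-phenyl-1,2-oxazol-4-yl)carbonyl]-3-(3-methylbut-2-en-1-yl)-5-(prop-1-en-2-yl)oxepan-2-one (prenyl trans to isopropenyl on the lactone ring)
Conditions: 5 (1.2 equiv), C2-symmetric N-spiro bis(binaphthyl) ammonium bromide with 3,4,5-trifluorophenyl groups at the 3,3′-positions (2 mol%, antipode matched to the 3S product), K2CO3 (solid, 2 equiv), toluene, −20 to 0 °C
Reagents that add atoms: prenyl bromide (compound 5), CC(C)=CCBr
Why: Asymmetric phase-transfer C-alkylation of a stabilised α-aroyl lactone enolate, in which the chiral ammonium ion pair exposes one enolate face to the soft allylic bromide so that prenyl should enter trans to isopropenyl and fix C8; the catalyst is used because the C5 substituent alone, 1,3 to the reacting carbon on a flexible seven-membered enolate, is not a dependable control element, and the matched antipode would be identified against an achiral run with Bu4NBr.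

Step 4
Reactants: 6 (3S,5S)-3-[(5-methyl-3-phenyl-1,2-oxazol-4-yl)carbonyl]-3-(3-methylbut-2-en-1-yl)-5-(prop-1-en-2-yl)oxepan-2-one
Product: 7 (5R)-6-hydroxy-5-[(2S)-4-hydroxy-2-(prop-1-en-2-yl)butyl]-5-(3-methylbut-2-en-1-yl)-3-phenyl-1,2-benzoxazol-4(5H)-one
Conditions: 6 added slowly to LiHMDS [LiN(SiMe3)2] (2.3 equiv), THF (0.02 M), −78 °C, then to −20 °C; AcOH quench at −78 °C
Reagents that add atoms: none
Why: The amide base removes a proton from the isoxazole 5-methyl group, the only acidic C–H in 6 and activated through the isoxazole C5=C4 bond by the C7 ketone; the extended enolate attacks the lactone carbonyl through its exocyclic carbon, the tetrahedral intermediate expels the C4′ alkoxide, and the second equivalent of base deprotonates the new C4a–H between C8a=O and the heteroarene, which makes the sequence irreversible. The closest known reaction type is lateral metalation of a 5-methylisoxazole followed by Claisen-type acylation, run here intramolecularly as a Dieckmann condensation on a lactone with release of the alcohol. The one new ring, the carbocycle C4a–C5–C6–C7–C8–C8a, closes in the 6-(enolendo)-exo-trig mode. No stereocentre is formed, and C8 (quaternary, not enolisable) and C2′ (not acidic) should pass through unchanged. The step needs addition to the lactone carbonyl and not cleavage of the C7–C8 bond (retro-Claisen loss of the acyl group); this is secured by the non-nucleophilic base, the lack of any other acidic proton, the six-membered transition state and the stabilised enolate sink. Inverse addition into excess base at low temperature keeps the freed alkoxide away from unreacted 6.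

Step 5
Reactants: 7 (5R)-6-hydroxy-5-[(2S)-4-hydroxy-2-(prop-1-en-2-yl)butyl]-5-(3-methylbut-2-en-1-yl)-3-phenyl-1,2-benzoxazol-4(5H)-one; 8 3-methylbut-2-enal
Product: 10 pyrano-fused isoxazole ketone [2,2-dimethyl-2H-pyran fused at C4a=C8a with O1 on C8a; isoxazole fused at C5–C6 with its oxygen on C5 and C(Ph)=N on C6; C7 ketone; C8 (R) carries prenyl and the (2S)-4-hydroxy-2-(prop-1-en-2-yl)butyl chain], via oxatriene Knoevenagel adduct 9 (not isolated)
Conditions: 8 (2 equiv), ethylenediammonium diacetate (20 mol%), toluene, 60 °C
Reagents that add atoms: 3-methylbut-2-enal (compound 8), CC(C)=CC=O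
Why: Knoevenagel condensation at C4a of the vinylogous acid followed by 6π-oxa-electrocyclisation of the 1-oxatriene 9 (formal [3+3] chromene annulation); the pyran can close only on the C8a oxygen because the C5 oxygen is held in the isoxazole ring.

Step 6
Reactants: 10 pyrano-fused isoxazole ketone with the C4′ primary alcohol
Product: 11 the corresponding C4′ aldehyde (C8 and C2′ unchanged)
Conditions: Dess–Martin periodinane (1.3 equiv), CH2Cl2, 0 °C to rt
Reagents that add atoms: none
Why: Dess–Martin oxidation of a primary alcohol should stop at the aldehyde under non-aqueous conditions that spare the dienone, the 2H-pyran, the alkenes and the isoxazole; C2′ is β to the new carbonyl and cannot epimerise.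

Step 7
Reactants: 11 C4′ aldehyde; 12 ethyl 2-(triphenylphosphoranylidene)propanoate
Product: 13 ethyl (E)-2-methyl-2-enoate [C4′H=C5′(CH3)CO2Et on the pyrano-fused isoxazole ketone; C8 (R), C2′ (R, by change of priority only)]
Conditions: 12 (1.5 equiv), toluene, 60 °C
Reagents that add atoms: ethyl 2-(triphenylphosphoranylidene)propanoate (compound 12), CCOC(=O)C(C)=P(c1ccccc1)(c1ccccc1)c1ccccc1
Why: Wittig olefination with an α-methyl ester-stabilised ylide should react only with the aldehyde, not with the conjugated C7 ketone, and should give the (E)-trisubstituted enoate, as is usual for stabilised ylides.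

Step 8
Reactants: 13 ethyl (E)-enoate of the pyrano-fused isoxazole ketone
Product: 14 primary enaminone [C6=C(NH2)Ph flanked by C5=O and C7=O; pyran, prenyl, isopropenyl and ethyl enoate unchanged]
Conditions: Mo(CO)6 (1.0 equiv), MeCN/H2O (10:1), 80 °C
Reagents that add atoms: none
Why: Reductive N–O cleavage of the isoxazole by zerovalent molybdenum with water as the proton source should unmask the C5 carbonyl and leave the benzoyl carbon as a primary enaminone, a method known to spare alkenes, enoates and enones.

Step 9
Reactants: 14 primary enaminone ethyl ester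
Product: 16 (2E,5R)-6-[(8S)-6-benzoyl-7-hydroxy-2,2-dimethyl-8-(3-methylbut-2-en-1-yl)-5-oxo-5,8-dihydro-2H-chromen-8-yl]-2-methyl-5-(prop-1-en-2-yl)hex-2-enoic acid (CNP0333091.1), via enaminone carboxylic acid 15 (not isolated)
Conditions: LiOH (aq, 6 equiv), THF/MeOH, rt, then 60 °C; 1 M HCl to pH 3
Reagents that add atoms: lithium hydroxide, [Li+].[OH-]; water, O
Why: Saponification of the ethyl ester at room temperature, then addition–elimination of hydroxide at the enaminone carbon (hydrolysis of a vinylogous amide, driven by the acidic β-triketone enolate), should release the acid and the 6-benzoyl-7-hydroxy-5-oxo system; neither stereocentre lies next to an enolisable position.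

Compound list
1 | 4-(prop-1-en-2-yl)cyclohexan-1-one | C=C(C)C1CCC(=O)CC1 | starting material
2 | (5S)-5-(prop-1-en-2-yl)oxepan-2-one | C=C(C)[C@@H]1CCOC(=O)CC1 | intermediate
3 | 5-methyl-3-phenyl-1,2-oxazole-4-carbonyl chloride | Cc1onc(-c2ccccc2)c1C(=O)Cl | starting material
4 | (5S)-3-[(5-methyl-3-phenyl-1,2-oxazol-4-yl)carbonyl]-5-(prop-1-en-2-yl)oxepan-2-one, C3 epimers | C=C(C)[C@@H]1CCOC(=O)C(C1)C(=O)c1c(C)onc1-c1ccccc1 | intermediate
5 | 1-bromo-3-methylbut-2-ene (prenyl bromide) | CC(C)=CCBr | starting material
6 | (3S,5S)-3-[(5-methyl-3-phenyl-1,2-oxazol-4-yl)carbonyl]-3-(3-methylbut-2-en-1-yl)-5-(prop-1-en-2-yl)oxepan-2-one | C=C(C)[C@@H]1CCOC(=O)[C@@](CC=C(C)C)(C1)C(=O)c1c(C)onc1-c1ccccc1 | intermediate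
7 | (5R)-6-hydroxy-5-[(2S)-4-hydroxy-2-(prop-1-en-2-yl)butyl]-5-(3-methylbut-2-en-1-yl)-3-phenyl-1,2-benzoxazol-4(5H)-one | C=C(C)[C@H](CCO)C[C@@]1(CC=C(C)C)C(=O)c2c(-c3ccccc3)noc2C=C1O | intermediate
8 | 3-methylbut-2-enal | CC(C)=CC=O | starting material
9 | oxatriene Knoevenagel adduct: (5R)-5-[(2S)-4-hydroxy-2-(prop-1-en-2-yl)butyl]-7-(3-methylbut-2-en-1-ylidene)-5-(3-methylbut-2-en-1-yl)-3-phenyl-1,2-benzoxazole-4,6(5H,7H)-dione | C=C(C)[C@H](CCO)C[C@@]1(CC=C(C)C)C(=O)c2c(-c3ccccc3)noc2C(=CC=C(C)C)C1=O | intermediate
10 | pyrano-fused isoxazole ketone with free C4′ alcohol, C8 (R), C2′ (S) | C=C(C)[C@H](CCO)C[C@@]1(CC=C(C)C)C(=O)c2c(-c3ccccc3)noc2C4=C1OC(C)(C)C=C4 | intermediate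
11 | pyrano-fused isoxazole ketone with C4′ aldehyde, C8 (R), C2′ (S) | C=C(C)[C@H](CC=O)C[C@@]1(CC=C(C)C)C(=O)c2c(-c3ccccc3)noc2C4=C1OC(C)(C)C=C4 | intermediate
12 | ethyl 2-(triphenylphosphoranylidene)propanoate | CCOC(=O)C(C)=P(c1ccccc1)(c1ccccc1)c1ccccc1 | starting material
13 | ethyl (E)-2-methyl-2-enoate of the pyrano-fused isoxazole ketone, C8 (R), C2′ (R) | C=C(C)[C@H](C/C=C(\C)C(=O)OCC)C[C@@]1(CC=C(C)C)C(=O)c2c(-c3ccccc3)noc2C4=C1OC(C)(C)C=C4 | intermediate
14 | primary enaminone ethyl ester [6-(amino(phenyl)methylidene)-5,7-dioxo chromene], C8 (R), C2′ (R) | C=C(C)[C@H](C/C=C(\C)C(=O)OCC)C[C@@]1(CC=C(C)C)C(=O)C(=C(N)c2ccccc2)C(=O)C2=C1OC(C)(C)C=C2 | intermediate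
15 | primary enaminone carboxylic acid | C=C(C)[C@H](C/C=C(\C)C(=O)O)C[C@@]1(CC=C(C)C)C(=O)C(=C(N)c2ccccc2)C(=O)C2=C1OC(C)(C)C=C2 | intermediate
16 | (2E,5R)-6-[(8S)-6-benzoyl-7-hydroxy-2,2-dimethyl-8-(3-methylbut-2-en-1-yl)-5-oxo-5,8-dihydro-2H-chromen-8-yl]-2-methyl-5-(prop-1-en-2-yl)hex-2-enoic acid | C=C(C)[C@H](C/C=C(\C)C(=O)O)C[C@@]1(CC=C(C)C)C(O)=C(C(=O)c2ccccc2)C(=O)C2=C1OC(C)(C)C=C2 | target

Total step count: 9 steps. Longest linear sequence: 9 steps (1 to 16); compounds 3, 5, 8 and 12 are purchased and enter directly.

Steps most likely to fail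

Step 4. Instead of ring closure, the tetrahedral intermediate or the freed alkoxide may cleave the C7–C8 bond (retro-Claisen), or the carbanion may fail to add to the hindered lactone carbonyl. The fallback makes the same C4a–C8a bond at the aldehyde oxidation level, where no alkoxide leaves and no acyl transfer is possible. It sets out from 6. Diisobutylaluminium hydride (i-Bu2AlH, 1.1 equiv, toluene, −78 °C) should reduce the lactone carbonyl in preference to the C7 ketone, which lies between a quaternary carbon and both flanking substituents of the isoxazole, and give the lactol F1. With LiN(SiMe3)2 (2.2 equiv, THF, −78 °C) the open hydroxy-aldehyde form of F1 should undergo intramolecular aldol addition of the same lateral carbanion and give the aldol diol F2. Dess–Martin periodinane in excess should oxidise both carbinols to the keto aldehyde F3, with the C8a ketone as its enol. Wittig olefination with excess 12 should then give the enol ethyl enoate F4, and annulation of F4 with 8 under the conditions of step 5 comes back to the route at 13. This costs one step more than steps 4 to 7.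

Step 3. Facial discrimination in the ion pair may be poor if the catalyst and the resident C2′ centre are mismatched, and O-prenylation may compete. The fallback uses a different chiral environment and a metal-bound electrophile. It sets out from 4. Asymmetric allylic alkylation with allyl acetate, Pd2(dba)3 as the source of zerovalent palladium, the (R,R)- or (S,S)-N,N′-(cyclohexane-1,2-diyl)bis[2-(diphenylphosphanyl)benzamide] ligand and tetramethylguanidine in toluene at −20 °C should give the 3-allyl lactone F5 by C-allylation only. Cross-metathesis of F5 with excess 2-methylbut-2-ene and second-generation Grubbs catalyst (CH2Cl2, 40 °C) converts allyl into prenyl and comes back to the route at 6; the 1,1-disubstituted isopropenyl group should not take part.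

Step 9. The hydrogen-bonded vinylogous amide may hydrolyse so slowly that the aqueous base needed starts to open the pyran (a vinylogous ester) or to cleave the benzoyl group. The fallback activates nitrogen as a leaving group. It sets out from 14. Boc2O with catalytic 4-(dimethylamino)pyridine in MeCN at rt should give the N-Boc enaminone F6. LiOH in THF/H2O at 0 °C to rt should then displace tert-butyl carbamate from the activated carbon and saponify the ester, and acidification comes back to the route at 16.

Further compounds
F1 | step 4 | lactol of 6 (2-hydroxyoxepane, hemiacetal carbon as anomer mixture) | C=C(C)[C@@H]1CCOC(O)[C@@](CC=C(C)C)(C1)C(=O)c1c(C)onc1-c1ccccc1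
F2 | step 4 | aldol diol (7 with C8a as secondary carbinol and C4a as CH2, carbinol epimers) | C=C(C)[C@H](CCO)C[C@@]1(CC=C(C)C)C(=O)c2c(-c3ccccc3)noc2CC1O
F3 | step 4 | keto aldehyde (7 with C4′ as aldehyde, C8a enol) | C=C(C)[C@H](CC=O)C[C@@]1(CC=C(C)C)C(=O)c2c(-c3ccccc3)noc2C=C1O
F4 | step 4 | enol ethyl enoate (13 without the pyran ring) | C=C(C)[C@H](C/C=C(\C)C(=O)OCC)C[C@@]1(CC=C(C)C)C(=O)c2c(-c3ccccc3)noc2C=C1O
F5 | step 3 | (3S,5S)-3-allyl-3-[(5-methyl-3-phenyl-1,2-oxazol-4-yl)carbonyl]-5-(prop-1-en-2-yl)oxepan-2-one | C=C(C)[C@@H]1CCOC(=O)[C@@](CC=C)(C1)C(=O)c1c(C)onc1-c1ccccc1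
F6 | step 9 | N-Boc enaminone ethyl ester | C=C(C)[C@H](C/C=C(\C)C(=O)OCC)C[C@@]1(CC=C(C)C)C(=O)C(=C(NC(=O)OC(C)(C)C)c2ccccc2)C(=O)C2=C1OC(C)(C)C=C2
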